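## Retrosynthetic overview
1. The target is an achiral 1,4-bis(indol-3-yl)-2,3,5,6-tetramethoxybenzene. The last operations are N-Boc removal and O-debenzylation, which frees the single phenol.
2. Disconnection A: the bond from the central ring to C3 of the 6-methoxyindole, made by Suzuki–Miyaura coupling of an aryl bromide with an N-Boc-indol-3-yl boronate. The boronate comes from iridium-catalysed C–H borylation.
3. Disconnection B (new step): the bond from the central ring to C3 of the 5-benzyloxyindole, made by acid-triggered SN2′ substitution and aromatisation of a bromoquinone bisketal with the free (NH)-indole.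
4. The bisketal comes from 1,2,4,5-tetramethoxybenzene by monobromination and anodic methoxylation.
5. Ring order: no ring is built, because the central benzene and both indoles are bought intact. The central ring is dearomatised in step 2 and re-aromatised in step 3.

Assumption: the SMILES holds no stereocentre. The central ring carries identical methoxy groups on both sides of each aryl–indolyl axis, so no stable axial chirality exists either. The target is treated as achiral and no enantioselective step is needed.

## Route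

Step 1
Reactants: 1 1,2,4,5-tetramethoxybenzene
Product: 2 3-bromo-1,2,4,5-tetramethoxybenzene
Conditions: NBS (1.0 equiv), MeCN, 0 °C to rt
Reagents that add atoms: N-bromosuccinimide (NBS), O=C1CCC(=O)N1Br
Why: Electrophilic aromatic bromination (SEAr); the two free positions of 1 are equivalent and doubly ortho-activated, and the first bromine deactivates the ring enough for one equivalent of NBS to stop at the monobromide.

Step 2
Reactants: 2 3-bromo-1,2,4,5-tetramethoxybenzene
Product: 3 1-bromo-2,3,3,5,6,6-hexamethoxycyclohexa-1,4-diene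
Conditions: undivided cell, Pt anode, Pt cathode, 1% KOH in MeOH, constant current (about 2.2 F/mol), 0 °C; basic work-up, filtration through basic alumina
Reagents that add atoms: methanol, CO
Why: Anodic methoxylation of a 1,4-dimethoxyarene to a quinone bisketal; the radical cation carries its charge on the methoxy-bearing carbons, methoxide adds ipso at two para-related positions (both possible pairs give the same compound by symmetry), the basic medium protects the ketals, and the C–Br bond survives as it does for simpler bromodimethoxybenzenes.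

Step 3
Reactants: 3 1-bromo-2,3,3,5,6,6-hexamethoxycyclohexa-1,4-diene; 4 5-(benzyloxy)-1H-indole (1.2 equiv)
Product: 6 5-(benzyloxy)-3-(4-bromo-2,3,5,6-tetramethoxyphenyl)-1H-indole, via dienyl adduct 5 (not isolated)
Conditions: (PhO)2P(O)OH (10 mol %), HFIP/CH2Cl2 1:4, 5 Å MS, −20 °C to rt
Reagents that add atoms: none
Why: Proposed new method: Friedel–Crafts arylation of a free (NH)-indole by a quinone bisketal through SN2′ substitution followed by aromatisation; the acid reversibly ionises either ketal, but only the cation from the ketal next to C–Br (a pentadienyl cation stabilised by two methoxy groups at charged positions) has an unsubstituted terminus; the nucleophilic C3 of 4 adds at that C–H carbon to give 5, and loss of methanol across the new sp3 C–H and the neighbouring ketal carbon restores the benzene ring irreversibly, so indole C3 ends up para to bromine without metal, N-protection or external oxidant; attack at the bromine- or methoxy-bearing termini is hindered and cannot aromatise; HFIP and the sieves hold back the released methanol, which is the main competing nucleophile; the single stereocentre of 5 is racemic and vanishes on aromatisation; the closest known reaction types are the acid-promoted biaryl coupling of quinone monoacetals with electron-rich arenes and the acid-catalysed conversion of quinone bisketals into alkoxyarenes by methanol.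

Step 4
Reactants: 7 6-methoxy-1H-indole
Product: 8 tert-butyl 6-methoxy-1H-indole-1-carboxylate
Conditions: Boc2O (1.1 equiv), DMAP (5 mol %), MeCN, rt
Reagents that add atoms: di-tert-butyl dicarbonate (Boc2O), CC(C)(C)OC(=O)OC(=O)OC(C)(C)C
Why: DMAP-catalysed N-acylation (carbamate protection) masks the N–H and places a bulky group next to C2 and C7 for the following borylation.

Step 5
Reactants: 8 tert-butyl 6-methoxy-1H-indole-1-carboxylate
Product: 9 tert-butyl 6-methoxy-3-(4,4,5,5-tetramethyl-1,3,2-dioxaborolan-2-yl)-1H-indole-1-carboxylate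
Conditions: [Ir(OMe)(cod)]2 (1.5 mol %), dtbpy (3 mol %), B2pin2 (1.0 equiv), THF, 60 °C
Reagents that add atoms: bis(pinacolato)diboron (B2pin2), CC1(C)OB(OC1(C)C)B1OC(C)(C)C(C)(C)O1
Why: Iridium-catalysed aromatic C–H borylation under steric control; Boc shields C2 and C7, the methoxy group shields C5 and C7, and the peri position C4 is slow, so the heteroaryl C3–H is borylated.

Step 6
Reactants: 6 5-(benzyloxy)-3-(4-bromo-2,3,5,6-tetramethoxyphenyl)-1H-indole; 9 tert-butyl 6-methoxy-3-(4,4,5,5-tetramethyl-1,3,2-dioxaborolan-2-yl)-1H-indole-1-carboxylate (1.4 equiv)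
Product: 10 tert-butyl 3-{4-[5-(benzyloxy)-1H-indol-3-yl]-2,3,5,6-tetramethoxyphenyl}-6-methoxy-1H-indole-1-carboxylate
Conditions: Pd(OAc)2 (5 mol %), SPhos (10 mol %), K3PO4 (3 equiv), 1,4-dioxane/H2O 5:1, 90 °C
Reagents that add atoms: none
Why: Suzuki–Miyaura cross-coupling; the bulky electron-rich phosphine speeds oxidative addition of zerovalent palladium into the di-ortho-methoxy aryl bromide and reductive elimination of the hindered biaryl, the free indole N–H and the benzyl ether tolerate aqueous phosphate, and any partial Boc loss is harmless because step 7 removes the group.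

Step 7
Reactants: 10 tert-butyl 3-{4-[5-(benzyloxy)-1H-indol-3-yl]-2,3,5,6-tetramethoxyphenyl}-6-methoxy-1H-indole-1-carboxylate
Product: 11 5-(benzyloxy)-3-[2,3,5,6-tetramethoxy-4-(6-methoxy-1H-indol-3-yl)phenyl]-1H-indole
Conditions: K2CO3 (2 equiv), MeOH/THF 3:1, 60 °C
Reagents that add atoms: none
Why: Base-catalysed methanolysis (acyl transfer) of the activated indole carbamate, whose indolide is a good leaving group, leaves the aryl methyl ethers and the benzyl ether untouched and avoids strong acid on two electron-rich indoles.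

Step 8
Reactants: 11 5-(benzyloxy)-3-[2,3,5,6-tetramethoxy-4-(6-methoxy-1H-indol-3-yl)phenyl]-1H-indole
Product: 12 3-[2,3,5,6-tetramethoxy-4-(6-methoxy-1H-indol-3-yl)phenyl]-1H-indol-5-ol
Conditions: H2 (1 atm), Pd/C (10 wt % palladium on carbon), EtOAc/MeOH 1:1, rt
Reagents that add atoms: none
Why: Catalytic hydrogenolysis cleaves only the benzylic C–O bond, as is standard for 5-benzyloxyindoles; the five methyl ethers and both indole rings are inert at 1 atm, and no stereocentre is involved.

## Compound list
1 | 1,2,4,5-tetramethoxybenzene | COc1cc(OC)c(OC)cc1OC | starting material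
2 | 3-bromo-1,2,4,5-tetramethoxybenzene | COc1cc(OC)c(OC)c(Br)c1OC | intermediate
3 | 1-bromo-2,3,3,5,6,6-hexamethoxycyclohexa-1,4-diene (bis(dimethyl ketal) of 3-bromo-2,5-dimethoxy-1,4-benzoquinone) | COC1=C(Br)C(OC)(OC)C(OC)=CC1(OC)OC | intermediate
4 | 5-(benzyloxy)-1H-indole | c1ccc(COc2ccc3[nH]ccc3c2)cc1 | starting material
5 | 5-(benzyloxy)-3-(4-bromo-2,3,5,6,6-pentamethoxycyclohexa-2,4-dien-1-yl)-1H-indole (racemic, transient, not isolated) | COC1=C(Br)C(OC)=C(OC)C(c2c[nH]c3ccc(OCc4ccccc4)cc23)C1(OC)OC | intermediate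
6 | 5-(benzyloxy)-3-(4-bromo-2,3,5,6-tetramethoxyphenyl)-1H-indole | COc1c(Br)c(OC)c(OC)c(-c2c[nH]c3ccc(OCc4ccccc4)cc23)c1OC | intermediate
7 | 6-methoxy-1H-indole | COc1ccc2cc[nH]c2c1 | starting material
8 | tert-butyl 6-methoxy-1H-indole-1-carboxylate | COc1ccc2ccn(C(=O)OC(C)(C)C)c2c1 | intermediate
9 | tert-butyl 6-methoxy-3-(4,4,5,5-tetramethyl-1,3,2-dioxaborolan-2-yl)-1H-indole-1-carboxylate | COc1ccc2c(B3OC(C)(C)C(C)(C)O3)cn(C(=O)OC(C)(C)C)c2c1 | intermediate
10 | tert-butyl 3-{4-[5-(benzyloxy)-1H-indol-3-yl]-2,3,5,6-tetramethoxyphenyl}-6-methoxy-1H-indole-1-carboxylate | COc1ccc2c(-c3c(OC)c(OC)c(-c4c[nH]c5ccc(OCc6ccccc6)cc45)c(OC)c3OC)cn(C(=O)OC(C)(C)C)c2c1 | intermediate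
11 | 5-(benzyloxy)-3-[2,3,5,6-tetramethoxy-4-(6-methoxy-1H-indol-3-yl)phenyl]-1H-indole | COc1ccc2c(-c3c(OC)c(OC)c(-c4c[nH]c5ccc(OCc6ccccc6)cc45)c(OC)c3OC)c[nH]c2c1 | intermediate
12 | 3-[2,3,5,6-tetramethoxy-4-(6-methoxy-1H-indol-3-yl)phenyl]-1H-indol-5-ol (achiral) | COc1ccc2c(-c3c(OC)c(OC)c(-c4c[nH]c5ccc(O)cc45)c(OC)c3OC)c[nH]c2c1 | target

## Step count and risks
Total step count: 8.
Longest linear sequence: 6 steps (steps 1, 2, 3, 6, 7, 8). Steps 4 and 5 form the second branch.

Three steps most likely to fail:

**Step 3 (the new reaction).**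
- Risks: the released methanol may return at the C–H terminus and give bromopentamethoxybenzene. The indole may attack a methoxy-bearing terminus. Traces of water may hydrolyse 3.
- The fallback uses only known cross-coupling. It sets out from 2 and 4 and comes back to the route at 6.
- A second bromination of 2 (NBS, MeCN, rt to 40 °C) gives 1,4-dibromo-2,3,5,6-tetramethoxybenzene F1.
- In parallel, 4 is iodinated (I2, KOH, DMF, rt) to 5-(benzyloxy)-3-iodo-1H-indole F2.
- F2 is protected (Boc2O, DMAP, CH2Cl2) as tert-butyl 5-(benzyloxy)-3-iodo-1H-indole-1-carboxylate F3.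
- Miyaura borylation of F3 (B2pin2, PdCl2(dppf), KOAc, dioxane, 80 °C) gives tert-butyl 5-(benzyloxy)-3-(4,4,5,5-tetramethyl-1,3,2-dioxaborolan-2-yl)-1H-indole-1-carboxylate F4.
- Suzuki–Miyaura mono-coupling of F4 with three equivalents of F1 (Pd(OAc)2, SPhos, K3PO4, dioxane/H2O, 90 °C, excess F1 recovered) gives tert-butyl 5-(benzyloxy)-3-(4-bromo-2,3,5,6-tetramethoxyphenyl)-1H-indole-1-carboxylate F5.
- Methanolysis of F5 (K2CO3, MeOH, 60 °C) gives 6.

**Step 2 (anodic bisketal formation).**
- Risks: over-oxidation, cathodic loss of bromine, or ketal hydrolysis during isolation.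
- The fallback builds the benzyloxyindole ring on the arene instead of joining a finished indole. It sets out from 2 and comes back at 6, bypassing 3, 4 and 5.
- Rieche formylation of 2 at its only free position (Cl2CHOMe, TiCl4, CH2Cl2, −10 °C) gives 4-bromo-2,3,5,6-tetramethoxybenzaldehyde F6.
- Wittig methoxymethylenation of F6 ((methoxymethyl)triphenylphosphonium chloride, KOtBu, THF, 0 °C) gives 1-bromo-2,3,5,6-tetramethoxy-4-(2-methoxyethenyl)benzene F7 as an E/Z mixture.
- Heating F7 with commercial 4-(benzyloxy)phenylhydrazine hydrochloride in EtOH at 80 °C forms (4-bromo-2,3,5,6-tetramethoxyphenyl)acetaldehyde 4-(benzyloxy)phenylhydrazone F8.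
- F8 undergoes the Fischer indole synthesis in the same pot ([3,3] shift, cyclisation, loss of ammonia). This gives 6 regiospecifically, because the hydrazine is para-substituted.

**Step 6 (hindered Suzuki–Miyaura coupling).**
- Risks: slow oxidative addition into the electron-rich di-ortho-methoxy bromide, and protodeboronation of 9.
- The fallback constructs the methoxyindole ring by Larock heteroannulation. It sets out from 6 and comes back at 11, so 7 to 10 are not needed.
- Copper-free Sonogashira coupling of 6 with ethynyltriethylsilane (PdCl2(MeCN)2, XPhos, Cs2CO3, MeCN, 80 °C) gives 5-(benzyloxy)-3-{2,3,5,6-tetramethoxy-4-[(triethylsilyl)ethynyl]phenyl}-1H-indole F9.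
- Annulation of F9 with commercial 2-iodo-5-methoxyaniline (Pd(OAc)2, Na2CO3, LiCl, DMF, 100 °C) places the silyl group at C2 and the aryl group at C3. The product is 3-{4-[5-(benzyloxy)-1H-indol-3-yl]-2,3,5,6-tetramethoxyphenyl}-6-methoxy-2-(triethylsilyl)-1H-indole F10.
- Protodesilylation of F10 (TBAF, wet THF, 60 °C) gives 11.

## Further compounds
F1 | step 3 | 1,4-dibromo-2,3,5,6-tetramethoxybenzene | COc1c(Br)c(OC)c(OC)c(Br)c1OC
F2 | step 3 | 5-(benzyloxy)-3-iodo-1H-indole | Ic1c[nH]c2ccc(OCc3ccccc3)cc12
F3 | step 3 | tert-butyl 5-(benzyloxy)-3-iodo-1H-indole-1-carboxylate | CC(C)(C)OC(=O)n1cc(I)c2cc(OCc3ccccc3)ccc21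
F4 | step 3 | tert-butyl 5-(benzyloxy)-3-(4,4,5,5-tetramethyl-1,3,2-dioxaborolan-2-yl)-1H-indole-1-carboxylate | CC(C)(C)OC(=O)n1cc(B2OC(C)(C)C(C)(C)O2)c2cc(OCc3ccccc3)ccc21
F5 | step 3 | tert-butyl 5-(benzyloxy)-3-(4-bromo-2,3,5,6-tetramethoxyphenyl)-1H-indole-1-carboxylate | COc1c(Br)c(OC)c(OC)c(-c2cn(C(=O)OC(C)(C)C)c3ccc(OCc4ccccc4)cc23)c1OC
F6 | step 2 | 4-bromo-2,3,5,6-tetramethoxybenzaldehyde | COc1c(Br)c(OC)c(OC)c(C=O)c1OC
F7 | step 2 | 1-bromo-2,3,5,6-tetramethoxy-4-(2-methoxyethenyl)benzene (E/Z mixture) | COC=Cc1c(OC)c(OC)c(Br)c(OC)c1OC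
F8 | step 2 | (4-bromo-2,3,5,6-tetramethoxyphenyl)acetaldehyde 4-(benzyloxy)phenylhydrazone | COc1c(Br)c(OC)c(OC)c(CC=NNc2ccc(OCc3ccccc3)cc2)c1OC
F9 | step 6 | 5-(benzyloxy)-3-{2,3,5,6-tetramethoxy-4-[(triethylsilyl)ethynyl]phenyl}-1H-indole | CC[Si](CC)(CC)C#Cc1c(OC)c(OC)c(-c2c[nH]c3ccc(OCc4ccccc4)cc23)c(OC)c1OC
F10 | step 6 | 3-{4-[5-(benzyloxy)-1H-indol-3-yl]-2,3,5,6-tetramethoxyphenyl}-6-methoxy-2-(triethylsilyl)-1H-indole | COc1ccc2c(-c3c(OC)c(OC)c(-c4c[nH]c5ccc(OCc6ccccc6)cc45)c(OC)c3OC)c([Si](CC)(CC)CC)[nH]c2c1
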